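**Retrosynthetic overview**

- Target ⇐ global debenzylation of its tetra-O-benzyl ether. The 1,4-dioxane ring is the only ring built (all three arenes are bought); it is closed in the penultimate step by intramolecular aryl C–O coupling of a threo bromo alcohol (C-7–O bond, retention).
- Threo bromo alcohol ⇐ catalyst-controlled transfer hydrogenation of an (R)-α-aryloxy ketone ⇐ Mitsunobu etherification (C-8–O bond, inversion) of an (S)-acyloin with a 2-bromo-4-styrylphenol.
- Key C–C disconnection, C-7–C-8: (S)-acyloin ⇐ carbene-catalysed asymmetric cross-acyloin reaction. The Breslow intermediate (acyl anion equivalent) of O-benzylsyringaldehyde adds to benzyloxyacetaldehyde, so two carbonyl carbons are joined and C-8 is set in the same step.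
- Bromostilbene phenol ⇐ Horner–Wadsworth–Emmons olefination of 3-bromo-4-hydroxybenzaldehyde with a 3,5-bis(benzyloxy)benzylphosphonate (Arbuzov from the bromide).

**Assumptions**

- Lignan numbering is used for the propane unit: C-7 (carries the syringyl ring), C-8 (carries CH2OH), C-9 (CH2OH).
- O-Benzylsyringaldehyde, benzyloxyacetaldehyde, 3,5-bis(benzyloxy)benzyl bromide and 3-bromo-4-hydroxybenzaldehyde are taken as catalogue chemicals.
- The sense of induction of the triazolium salt in step 1 is to be established for this substrate pair on the first run; both enantiomers of the salt are equally available.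

**Route**

Step 1
Reactants: 1 4-(benzyloxy)-3,5-dimethoxybenzaldehyde; 2 (benzyloxy)acetaldehyde
Product: 3 (2S)-3-(benzyloxy)-1-[4-(benzyloxy)-3,5-dimethoxyphenyl]-2-hydroxypropan-1-one
Conditions: cis-2-(pentafluorophenyl)-5a,10b-dihydro-4H,6H-indeno[2,1-b][1,2,4]triazolo[4,3-d][1,4]oxazin-2-ium tetrafluoroborate (10 mol %, the appropriate enantiomer for the (S)-acyloin), iPr2NEt (20 mol %), toluene, 0 °C; 1 in excess (2.5 equiv, recovered), 2 added by syringe pump over 10 h
Reagents that add atoms: none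
Why: Proposed new method: the carbene adds to non-enolisable 1 to give the Breslow intermediate, an acyl anion equivalent that is nucleophilic at the former carbonyl carbon, and this attacks the strongly electrophilic α-alkoxy aldehyde 2 held at low concentration, so two carbonyl carbons are joined and the C-8 stereocentre is set by the face selection of the aminoindanol backbone; 1 is too electron-rich to act as acceptor, the self-acyloin of 2 forms reversibly, and the aryl-conjugated ketone 3 is the thermodynamic sink; the closest known reactions are carbene-catalysed cross-acyloin condensations of aryl aldehydes with acetaldehyde or formaldehyde, enantioselective triazolium benzoin condensations, and thiamine-enzyme carboligations of aryl aldehydes with alkoxyacetaldehydes (cross-benzoin reaction).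

Step 2
Reactants: 4 3,5-bis(benzyloxy)benzyl bromide
Product: 5 diethyl [3,5-bis(benzyloxy)benzyl]phosphonate
Conditions: P(OEt)3 (3 equiv, neat), 130 °C; excess removed under vacuum
Reagents that add atoms: triethyl phosphite, CCOP(OCC)OCC
Why: Michaelis–Arbuzov reaction: phosphorus displaces the benzylic bromide and bromide dealkylates the phosphonium ion; no stereocentre is involved.

Step 3
Reactants: 5 diethyl [3,5-bis(benzyloxy)benzyl]phosphonate; 6 3-bromo-4-hydroxybenzaldehyde
Product: 7 2-bromo-4-[(E)-2-[3,5-bis(benzyloxy)phenyl]ethenyl]phenol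
Conditions: KOtBu (3.2 equiv), DMF, 0 °C → rt (50 °C if slow); NH4Cl work-up
Reagents that add atoms: none
Why: Horner–Wadsworth–Emmons olefination: the semi-stabilised benzylphosphonate anion adds reversibly to the aldehyde and phosphate is lost from the anti adduct to give the E-alkene; one equivalent of base is consumed by the phenol, whose phenoxide is attenuated by the ortho bromine so the aldehyde stays reactive in DMF.

Step 4
Reactants: 3 (2S)-3-(benzyloxy)-1-[4-(benzyloxy)-3,5-dimethoxyphenyl]-2-hydroxypropan-1-one; 7 2-bromo-4-[(E)-2-[3,5-bis(benzyloxy)phenyl]ethenyl]phenol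
Product: 8 (2R)-3-(benzyloxy)-1-[4-(benzyloxy)-3,5-dimethoxyphenyl]-2-{4-[(E)-2-[3,5-bis(benzyloxy)phenyl]ethenyl]-2-bromophenoxy}propan-1-one
Conditions: PPh3 (1.5 equiv), DIAD (1.5 equiv), toluene, 0 °C → rt
Reagents that add atoms: none
Why: Mitsunobu reaction: the α-ketol hydroxyl is activated as an alkoxyphosphonium ion and displaced in SN2 fashion by the acidic 2-bromophenol (pKa about 8.5), which inverts C-8 from S to R; the phenol oxygen para to the styryl group is thereby attached to C-8, and the cold, near-neutral conditions limit enolisation of the α-aryloxy ketone.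

Step 5
Reactants: 8 (2R)-3-(benzyloxy)-1-[4-(benzyloxy)-3,5-dimethoxyphenyl]-2-{4-[(E)-2-[3,5-bis(benzyloxy)phenyl]ethenyl]-2-bromophenoxy}propan-1-one
Product: 9 (1R,2R)-3-(benzyloxy)-1-[4-(benzyloxy)-3,5-dimethoxyphenyl]-2-{4-[(E)-2-[3,5-bis(benzyloxy)phenyl]ethenyl]-2-bromophenoxy}propan-1-ol (threo)
Conditions: RuCl[(S,S)-TsDPEN](p-cymene) (2 mol %), HCO2H/Et3N (5:2), EtOAc, 35 °C
Reagents that add atoms: none
Why: Noyori–Ikariya asymmetric transfer hydrogenation: the (S,S)-catalyst delivers hydride to the aryl ketone face that gives the 1R carbinol (same facial sense as (S)-1-phenylethanol from acetophenone; the descriptor differs only because C-8 outranks the aryl group), so C-7 is set under catalyst control to the threo (1R,2R) isomer, and the acidic formate medium leaves C-8, the stilbene, the aryl bromide and the benzyl ethers untouched.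

Step 6
Reactants: 9 (1R,2R)-3-(benzyloxy)-1-[4-(benzyloxy)-3,5-dimethoxyphenyl]-2-{4-[(E)-2-[3,5-bis(benzyloxy)phenyl]ethenyl]-2-bromophenoxy}propan-1-ol
Product: 10 (2R,3R)-3-[4-(benzyloxy)-3,5-dimethoxyphenyl]-2-[(benzyloxy)methyl]-6-[(E)-2-[3,5-bis(benzyloxy)phenyl]ethenyl]-2,3-dihydro-1,4-benzodioxine
Conditions: CuI (10 mol %), 1,10-phenanthroline (20 mol %), Cs2CO3 (2 equiv), toluene, 100 °C
Reagents that add atoms: none
Why: Copper-catalysed intramolecular Ullmann-type C–O coupling of the secondary alkoxide onto the ortho bromide closes the six-membered dioxane ring; the C-7–O bond of the alcohol is never broken, so both stereocentres are carried over with retention and the threo alcohol gives the trans-(2R,3R) benzodioxane.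

Step 7
Reactants: 10 (2R,3R)-3-[4-(benzyloxy)-3,5-dimethoxyphenyl]-2-[(benzyloxy)methyl]-6-[(E)-2-[3,5-bis(benzyloxy)phenyl]ethenyl]-2,3-dihydro-1,4-benzodioxine
Product: 11 5-[(E)-2-[(2R,3R)-3-(4-hydroxy-3,5-dimethoxyphenyl)-2-(hydroxymethyl)-2,3-dihydro-1,4-benzodioxin-6-yl]ethenyl]benzene-1,3-diol
Conditions: BCl3 (12 equiv), C6HMe5 (12 equiv), CH2Cl2, −78 → −20 °C; MeOH quench, aqueous work-up
Reagents that add atoms: none
Why: Lewis-acid debenzylation with pentamethylbenzene as a non-basic benzyl cation scavenger cleaves the three aryl benzyl ethers at −78 °C and the primary alkyl benzyl ether on warming, while aryl methyl ethers and the E-stilbene survive; ionisation of the benzylic C-7–O bond is disfavoured by the β-oxygen, and even a reversible opening would re-close to the thermodynamically preferred trans ring without touching C-8.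

**Compound list**

1 | 4-(benzyloxy)-3,5-dimethoxybenzaldehyde | COc1cc(C=O)cc(OC)c1OCc1ccccc1 | starting material
2 | (benzyloxy)acetaldehyde | O=CCOCc1ccccc1 | starting material
3 | (2S)-3-(benzyloxy)-1-[4-(benzyloxy)-3,5-dimethoxyphenyl]-2-hydroxypropan-1-one | COc1cc(C(=O)[C@@H](O)COCc2ccccc2)cc(OC)c1OCc1ccccc1 | intermediate
4 | 3,5-bis(benzyloxy)benzyl bromide | BrCc1cc(OCc2ccccc2)cc(OCc2ccccc2)c1 | starting material
5 | diethyl [3,5-bis(benzyloxy)benzyl]phosphonate | CCOP(=O)(Cc1cc(OCc2ccccc2)cc(OCc2ccccc2)c1)OCC | intermediate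
6 | 3-bromo-4-hydroxybenzaldehyde | O=Cc1ccc(O)c(Br)c1 | starting material
7 | 2-bromo-4-[(E)-2-[3,5-bis(benzyloxy)phenyl]ethenyl]phenol | Oc1ccc(/C=C/c2cc(OCc3ccccc3)cc(OCc3ccccc3)c2)cc1Br | intermediate
8 | (2R)-3-(benzyloxy)-1-[4-(benzyloxy)-3,5-dimethoxyphenyl]-2-{4-[(E)-2-[3,5-bis(benzyloxy)phenyl]ethenyl]-2-bromophenoxy}propan-1-one | COc1cc(C(=O)[C@@H](COCc2ccccc2)Oc2ccc(/C=C/c3cc(OCc4ccccc4)cc(OCc4ccccc4)c3)cc2Br)cc(OC)c1OCc1ccccc1 | intermediate
9 | (1R,2R)-3-(benzyloxy)-1-[4-(benzyloxy)-3,5-dimethoxyphenyl]-2-{4-[(E)-2-[3,5-bis(benzyloxy)phenyl]ethenyl]-2-bromophenoxy}propan-1-ol | COc1cc([C@@H](O)[C@@H](COCc2ccccc2)Oc2ccc(/C=C/c3cc(OCc4ccccc4)cc(OCc4ccccc4)c3)cc2Br)cc(OC)c1OCc1ccccc1 | intermediate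
10 | (2R,3R)-3-[4-(benzyloxy)-3,5-dimethoxyphenyl]-2-[(benzyloxy)methyl]-6-[(E)-2-[3,5-bis(benzyloxy)phenyl]ethenyl]-2,3-dihydro-1,4-benzodioxine | COc1cc([C@H]2Oc3cc(/C=C/c4cc(OCc5ccccc5)cc(OCc5ccccc5)c4)ccc3O[C@@H]2COCc2ccccc2)cc(OC)c1OCc1ccccc1 | intermediate
11 | 5-[(E)-2-[(2R,3R)-3-(4-hydroxy-3,5-dimethoxyphenyl)-2-(hydroxymethyl)-2,3-dihydro-1,4-benzodioxin-6-yl]ethenyl]benzene-1,3-diol | COc1cc([C@H]2Oc3cc(/C=C/c4cc(O)cc(O)c4)ccc3O[C@@H]2CO)cc(OC)c1O | target

**Step count and risks**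

Total: 7 steps. Longest linear sequence: 6 steps (4 → 5 → 7 → 8 → 9 → 10 → 11); 5 steps from 1 through the key step.

The three steps most likely to fail:

Step 1 (cross-acyloin). Likely failure modes are self-condensation of 2, loss of benzyloxide from the Breslow intermediate of 2, and erosion of ee by retro-benzoin or enolisation. The fallback sets out from 1 and 2 and comes back at 3. It replaces the small-molecule carbene by a thiamine-dependent enzyme of known selectivity and corrects the configuration afterwards. Benzaldehyde lyase from Pseudomonas fluorescens (thiamine diphosphate, MgSO4, phosphate buffer pH 8 with 30 % DMSO, 30 °C) ligates 1 as donor with 2 as acceptor to give (2R)-3-(benzyloxy)-1-[4-(benzyloxy)-3,5-dimethoxyphenyl]-2-hydroxypropan-1-one F1. Mitsunobu esterification with 4-nitrobenzoic acid (PPh3, DIAD, toluene, 0 °C) inverts C-8 and gives (2S)-1-(benzyloxy)-3-[4-(benzyloxy)-3,5-dimethoxyphenyl]-3-oxopropan-2-yl 4-nitrobenzoate F2. Cold methanolysis (catalytic K2CO3, MeOH, −20 °C) then releases 3. This costs two extra steps.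

Step 6 (copper ring closure). The hindered secondary benzylic alkoxide may couple slowly or be oxidised back to the ketone. The fallback sets out from 9 and comes back at 10. It turns the bromide into the nucleophile and closes the ring at C-7 by an ionisation pathway. Miyaura borylation (PdCl2(dppf), B2pin2, KOAc, dioxane, 80 °C) gives (1R,2R)-3-(benzyloxy)-1-[4-(benzyloxy)-3,5-dimethoxyphenyl]-2-{4-[(E)-2-[3,5-bis(benzyloxy)phenyl]ethenyl]-2-(4,4,5,5-tetramethyl-1,3,2-dioxaborolan-2-yl)phenoxy}propan-1-ol F3. Oxidation with NaBO3·4H2O in THF/water gives (1R,2R)-3-(benzyloxy)-1-[4-(benzyloxy)-3,5-dimethoxyphenyl]-2-{4-[(E)-2-[3,5-bis(benzyloxy)phenyl]ethenyl]-2-hydroxyphenoxy}propan-1-ol F4. Camphorsulfonic acid or BF3·OEt2 in CH2Cl2 at 0 °C then ionises the benzylic alcohol, and the neighbouring phenol traps the cation to give 10 as the thermodynamically favoured trans ring; C-8 is not involved.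

Step 7 (global debenzylation). The primary alkyl benzyl ether needs warming above −78 °C, where the benzylic C-7–O bond and the electron-rich stilbene are most exposed to the Lewis acid. The fallback sets out from 1 and comes back at 11. It changes the protecting group at C-9 to silyl, so that only aryl benzyl ethers remain for boron trichloride at −78 °C and the last group leaves with fluoride. Step 1 is run with (tert-butyldimethylsilyloxy)acetaldehyde in place of 2 to give (2S)-1-[4-(benzyloxy)-3,5-dimethoxyphenyl]-3-[(tert-butyldimethylsilyl)oxy]-2-hydroxypropan-1-one F5. Mitsunobu coupling with 7 as in step 4 gives (2R)-1-[4-(benzyloxy)-3,5-dimethoxyphenyl]-2-{4-[(E)-2-[3,5-bis(benzyloxy)phenyl]ethenyl]-2-bromophenoxy}-3-[(tert-butyldimethylsilyl)oxy]propan-1-one F6. Transfer hydrogenation as in step 5 gives (1R,2R)-1-[4-(benzyloxy)-3,5-dimethoxyphenyl]-2-{4-[(E)-2-[3,5-bis(benzyloxy)phenyl]ethenyl]-2-bromophenoxy}-3-[(tert-butyldimethylsilyl)oxy]propan-1-ol F7. Ring closure as in step 6 gives tert-butyl{[(2R,3R)-3-[4-(benzyloxy)-3,5-dimethoxyphenyl]-6-[(E)-2-[3,5-bis(benzyloxy)phenyl]ethenyl]-2,3-dihydro-1,4-benzodioxin-2-yl]methoxy}dimethylsilane F8. BCl3/C6HMe5 kept at −78 °C, followed by TBAF in THF at 0 °C, then gives 11.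

**Further compounds**

F1 | step 1 | (2R)-3-(benzyloxy)-1-[4-(benzyloxy)-3,5-dimethoxyphenyl]-2-hydroxypropan-1-one | COc1cc(C(=O)[C@H](O)COCc2ccccc2)cc(OC)c1OCc1ccccc1
F2 | step 1 | (2S)-1-(benzyloxy)-3-[4-(benzyloxy)-3,5-dimethoxyphenyl]-3-oxopropan-2-yl 4-nitrobenzoate | COc1cc(C(=O)[C@H](COCc2ccccc2)OC(=O)c2ccc(cc2)[N+](=O)[O-])cc(OC)c1OCc1ccccc1
F3 | step 6 | (1R,2R)-3-(benzyloxy)-1-[4-(benzyloxy)-3,5-dimethoxyphenyl]-2-{4-[(E)-2-[3,5-bis(benzyloxy)phenyl]ethenyl]-2-(4,4,5,5-tetramethyl-1,3,2-dioxaborolan-2-yl)phenoxy}propan-1-ol | COc1cc([C@@H](O)[C@@H](COCc2ccccc2)Oc2ccc(/C=C/c3cc(OCc4ccccc4)cc(OCc4ccccc4)c3)cc2B5OC(C)(C)C(C)(C)O5)cc(OC)c1OCc1ccccc1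
F4 | step 6 | (1R,2R)-3-(benzyloxy)-1-[4-(benzyloxy)-3,5-dimethoxyphenyl]-2-{4-[(E)-2-[3,5-bis(benzyloxy)phenyl]ethenyl]-2-hydroxyphenoxy}propan-1-ol | COc1cc([C@@H](O)[C@@H](COCc2ccccc2)Oc2ccc(/C=C/c3cc(OCc4ccccc4)cc(OCc4ccccc4)c3)cc2O)cc(OC)c1OCc1ccccc1
F5 | step 7 | (2S)-1-[4-(benzyloxy)-3,5-dimethoxyphenyl]-3-[(tert-butyldimethylsilyl)oxy]-2-hydroxypropan-1-one | COc1cc(C(=O)[C@@H](O)CO[Si](C)(C)C(C)(C)C)cc(OC)c1OCc1ccccc1
F6 | step 7 | (2R)-1-[4-(benzyloxy)-3,5-dimethoxyphenyl]-2-{4-[(E)-2-[3,5-bis(benzyloxy)phenyl]ethenyl]-2-bromophenoxy}-3-[(tert-butyldimethylsilyl)oxy]propan-1-one | COc1cc(C(=O)[C@@H](CO[Si](C)(C)C(C)(C)C)Oc2ccc(/C=C/c3cc(OCc4ccccc4)cc(OCc4ccccc4)c3)cc2Br)cc(OC)c1OCc1ccccc1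
F7 | step 7 | (1R,2R)-1-[4-(benzyloxy)-3,5-dimethoxyphenyl]-2-{4-[(E)-2-[3,5-bis(benzyloxy)phenyl]ethenyl]-2-bromophenoxy}-3-[(tert-butyldimethylsilyl)oxy]propan-1-ol | COc1cc([C@@H](O)[C@@H](CO[Si](C)(C)C(C)(C)C)Oc2ccc(/C=C/c3cc(OCc4ccccc4)cc(OCc4ccccc4)c3)cc2Br)cc(OC)c1OCc1ccccc1
F8 | step 7 | tert-butyl{[(2R,3R)-3-[4-(benzyloxy)-3,5-dimethoxyphenyl]-6-[(E)-2-[3,5-bis(benzyloxy)phenyl]ethenyl]-2,3-dihydro-1,4-benzodioxin-2-yl]methoxy}dimethylsilane | COc1cc([C@H]2Oc3cc(/C=C/c4cc(OCc5ccccc5)cc(OCc5ccccc5)c4)ccc3O[C@@H]2CO[Si](C)(C)C(C)(C)C)cc(OC)c1OCc1ccccc1
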